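**Retrosynthetic overview**
The strategy rests on the dimethoxyphenyl ring: its C1 carries the ketone carbon and lies between the two oxygen-bearing carbons C2 and C6. Cutting the C1–acyl bond and the C2–O bond gives 3-methoxybenzyne (C6 methoxy already in place) and a C9 carboxylic acid, joined by aryne insertion into the acyl C–O bond of the acid.
The acid, 9-[4-(benzyloxy)phenyl]nonanoic acid, comes from a Wittig reaction between the phosphonium salt of 8-bromooctanoic acid and 4-(benzyloxy)benzaldehyde, followed by saturation of the alkene with the benzyl ether kept.
After the insertion, the new ortho phenol is methylated and the benzyl ether is removed.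
No ring is formed at any stage; both benzene rings are bought intact and only chain, acyl and ether bonds are made.

Key step: step 4

Remark: alkene 5 is expected as a Z-rich mixture of geometric isomers. It is drawn as the Z isomer and used as the mixture, because step 3 removes the double bond. The target has no stereocentre.

**Route**

Step 1
Reactants: 1 8-bromooctanoic acid
Product: 2 (7-carboxyheptyl)triphenylphosphonium bromide
Conditions: PPh3 (1.1 equiv), MeCN, reflux
Reagents that add atoms: triphenylphosphine, c1ccc(cc1)P(c1ccccc1)c1ccccc1
Why: SN2 quaternisation of an unhindered primary alkyl bromide by triphenylphosphine (phosphonium salt formation), which the free carboxylic acid tolerates.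

Step 2
Reactants: 2 (7-carboxyheptyl)triphenylphosphonium bromide; 3 4-(benzyloxy)benzaldehyde
Product: 5 (8Z)-9-[4-(benzyloxy)phenyl]non-8-enoic acid, via sodium ylide carboxylate 4 (not isolated)
Conditions: NaN(SiMe3)2 (2.2 equiv), THF, 0 °C; then 3, 0 °C to rt; aq. HCl work-up
Reagents that add atoms: none
Why: Wittig olefination in which the first equivalent of base forms the carboxylate and the second the non-stabilised ylide, which should add cleanly to the non-enolisable aromatic aldehyde; the alkene geometry is immaterial.

Step 3
Reactants: 5 (8Z)-9-[4-(benzyloxy)phenyl]non-8-enoic acid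
Product: 6 9-[4-(benzyloxy)phenyl]nonanoic acid
Conditions: TsNHNH2 (excess, in portions), NaOAc, DME/H2O, reflux
Reagents that add atoms: none
Why: Diimide reduction, a concerted syn transfer of two hydrogens from HN=NH to the disubstituted C=C, which cannot cleave the benzyl ether and leaves the acid untouched; the ether must stay because a free phenol would itself add to the aryne in step 4.

Step 4
Reactants: 6 9-[4-(benzyloxy)phenyl]nonanoic acid; 7 3-methoxy-2-(trimethylsilyl)phenyl trifluoromethanesulfonate
Product: 9 9-[4-(benzyloxy)phenyl]-1-(2-hydroxy-6-methoxyphenyl)nonan-1-one, via 3-methoxybenzyne 8 (not isolated)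
Conditions: 7 (1.5 equiv), CsF (4 equiv), THF, sealed tube, 125 °C
Reagents that add atoms: none
Why: Fluoride strips the trimethylsilyl group of 7 and triflate departs, a 1,2-elimination that releases 3-methoxybenzyne 8 in the presence of the cesium carboxylate of 6. The carboxylate oxygen adds to the aryne carbon remote from the methoxy group, which leaves the aryl anion on the carbon next to methoxy, where the C–O dipole stabilises it. That anion attacks the adjacent ester carbonyl (4-exo-trig) to a fleeting benzoxetene alkoxide, which opens by cleavage of the old acyl C–O bond to the cesium phenoxide of the ortho-acylphenol, so the aryl–acyl C–C bond and the aryl C–O bond form in one operation and no ring remains. The closest known reaction type is the fluoride-triggered insertion of arynes from silylaryl triflates into the C–O bond of carboxylic acids in hot THF, an anionic Fries-type acyl shift, and no stereocentre is created. The step needs regioselectivity (oxygen meta and acyl ortho to methoxy), secured by the inductive bias of the methoxy group flanking the triple bond, and needs acyl transfer to outrun protonation to the aryl ester, secured by heating in aprotic THF with the carbonyl held next to the anion. Chemoselectivity rests on the benzyl ether masking the only other nucleophilic oxygen and on the product phenol being tied up in a hydrogen bond to the new ketone.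

Step 5
Reactants: 9 9-[4-(benzyloxy)phenyl]-1-(2-hydroxy-6-methoxyphenyl)nonan-1-one
Product: 10 9-[4-(benzyloxy)phenyl]-1-(2,6-dimethoxyphenyl)nonan-1-one
Conditions: MeI, K2CO3, DMF, 40 °C
Reagents that add atoms: iodomethane, CI
Why: Williamson O-methylation of the only acidic OH; mild heating in a polar aprotic solvent should overcome the hydrogen bond to the ketone, and carbonate is too weak a base to enolise and C-methylate the ketone.

Step 6
Reactants: 10 9-[4-(benzyloxy)phenyl]-1-(2,6-dimethoxyphenyl)nonan-1-one
Product: 11 1-(2,6-dimethoxyphenyl)-9-(4-hydroxyphenyl)nonan-1-one (CNP0078073.0)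
Conditions: H2 (1 atm), Pd/C, EtOAc, rt, stopped after one equivalent of H2
Reagents that add atoms: none
Why: Catalytic hydrogenolysis of an aryl benzyl ether, which is fast at 1 atm, whereas the ketone is twisted out of conjugation and shielded by the two ortho methoxy groups and should not be reduced.

**Compound list**
1 | 8-bromooctanoic acid | OC(=O)CCCCCCCBr | starting material
2 | (7-carboxyheptyl)triphenylphosphonium bromide | OC(=O)CCCCCCC[P+](c1ccccc1)(c1ccccc1)c1ccccc1.[Br-] | intermediate
3 | 4-(benzyloxy)benzaldehyde | O=Cc1ccc(OCc2ccccc2)cc1 | starting material
4 | sodium 8-(triphenylphosphoranylidene)octanoate (ylide carboxylate, not isolated) | [Na+].[O-]C(=O)CCCCCCC=P(c1ccccc1)(c1ccccc1)c1ccccc1 | intermediate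
5 | (8Z)-9-[4-(benzyloxy)phenyl]non-8-enoic acid (Z-rich mixture, drawn as Z) | OC(=O)CCCCCC/C=C\c1ccc(OCc2ccccc2)cc1 | intermediate
6 | 9-[4-(benzyloxy)phenyl]nonanoic acid | OC(=O)CCCCCCCCc1ccc(OCc2ccccc2)cc1 | intermediate
7 | 3-methoxy-2-(trimethylsilyl)phenyl trifluoromethanesulfonate | COc1cccc(OS(=O)(=O)C(F)(F)F)c1[Si](C)(C)C | starting material
8 | 3-methoxybenzyne (not isolated) | COC1=CC=CC#C1 | intermediate
9 | 9-[4-(benzyloxy)phenyl]-1-(2-hydroxy-6-methoxyphenyl)nonan-1-one | COc1cccc(O)c1C(=O)CCCCCCCCc1ccc(OCc2ccccc2)cc1 | intermediate
10 | 9-[4-(benzyloxy)phenyl]-1-(2,6-dimethoxyphenyl)nonan-1-one | COc1cccc(OC)c1C(=O)CCCCCCCCc1ccc(OCc2ccccc2)cc1 | intermediate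
11 | 1-(2,6-dimethoxyphenyl)-9-(4-hydroxyphenyl)nonan-1-one (CNP0078073.0) | COc1cccc(OC)c1C(=O)CCCCCCCCc1ccc(O)cc1 | target

**Step count**
Total steps: 6. Longest linear sequence: 6 steps (1 → 2 → 5 → 6 → 9 → 10 → 11).

**Steps most likely to fail**

Step 4. The ortho aryl anion may be protonated before the acyl group migrates, so that the reaction stops at the aryl ester. The product phenoxide may also be arylated by surplus aryne, or the carboxylate may add with eroded regioselectivity. The fallback sets out from 6 and makes the ketone by aryllithium acylation in place of the aryne. Acid 6 would be activated with carbonyldiimidazole in CH2Cl2 and condensed with N,O-dimethylhydroxylamine hydrochloride to give N-methoxy-N-methyl-9-[4-(benzyloxy)phenyl]nonanamide F1. 1,3-Dimethoxybenzene would be lithiated between its two methoxy groups with n-BuLi in THF (directed ortho metalation) to give 2,6-dimethoxyphenyllithium F2. Addition of F2 to F1 at 0 °C, followed by an aqueous NH4Cl quench, should give the dimethoxy ketone directly. The fallback returns to the route at 10, so step 5 is skipped.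

Step 2. The doubly deprotonated phosphonium species may form incompletely or stay poorly soluble, giving low conversion, and acid may be lost while it is separated from triphenylphosphine oxide. The fallback sets out from 3 and builds the chain by alkene metathesis. Methylenation of 3 with Ph3P=CH2 (from MePPh3Br and KOtBu in THF) should give 1-(benzyloxy)-4-ethenylbenzene F3. Cross-metathesis of F3 with commercial non-8-enoic acid, using second-generation Grubbs catalyst in CH2Cl2 at reflux, should give (8E)-9-[4-(benzyloxy)phenyl]non-8-enoic acid F4. Diimide reduction of F4 under the conditions of step 3 returns to the route at 6.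

Step 3. Diimide may disproportionate faster than it reduces the aryl-conjugated alkene, leaving unreduced alkene that is hard to separate from the product. The fallback sets out from 5 and accepts loss of the protecting group. Exhaustive hydrogenation (H2, Pd/C, EtOH) should saturate the alkene and cleave the benzyl ether to give 9-(4-hydroxyphenyl)nonanoic acid F5. Double benzylation with benzyl bromide and K2CO3 in DMF should give benzyl 9-[4-(benzyloxy)phenyl]nonanoate F6. Saponification of the ester with LiOH in THF/H2O returns to the route at 6.

**Further compounds**
F1 | step 4 | N-methoxy-N-methyl-9-[4-(benzyloxy)phenyl]nonanamide | CON(C)C(=O)CCCCCCCCc1ccc(OCc2ccccc2)cc1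
F2 | step 4 | 2,6-dimethoxyphenyllithium | [Li]c1c(OC)cccc1OC
F3 | step 2 | 1-(benzyloxy)-4-ethenylbenzene | C=Cc1ccc(OCc2ccccc2)cc1
F4 | step 2 | (8E)-9-[4-(benzyloxy)phenyl]non-8-enoic acid | OC(=O)CCCCCC/C=C/c1ccc(OCc2ccccc2)cc1
F5 | step 3 | 9-(4-hydroxyphenyl)nonanoic acid | OC(=O)CCCCCCCCc1ccc(O)cc1
F6 | step 3 | benzyl 9-[4-(benzyloxy)phenyl]nonanoate | O=C(OCc1ccccc1)CCCCCCCCc1ccc(OCc2ccccc2)cc1
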